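**Plan**

- Numbering used throughout: C1 (quaternary fusion carbon, Me), C2, C3, C4 (isopropyl carbinol), C5 (fusion CH), C6 (anisoate), C7, C8 (Me), C9, C10 (acetate); β is the face of the C1 methyl group.
- Enabling feature: the cycloheptene ring C5–C6–C7–C8–C9–C10–C1, fused to the cyclopentane at C1–C5, is the [3,3] image of a cis-divinylcyclopropane C5/C10/C1 whose third carbon is the quaternary C1. The C6 oxygen maps onto a silyloxyvinyl group on C5 and the C8 methyl onto an (E)-propenyl group on C10.
- Retrosynthesis: both esters off; C8=C9/C10–OH back to a C9=C10 olefin (epoxide, selenide, selenoxide); C6–OH to the ketone; the C4–isopropyl bond; then C7–C8 (Cope, restoring C5–C10); then C5–C1 and C5–C10 (carbenoid plus E olefin); finally C2–C3 (diketone dianion alkylation) and C1=C10 (Wittig).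
- Forward: an acyclic diazo trienone is built from crotonaldehyde, a propionate ylide and acetylacetone. One carbenoid step closes cyclopentanone and cyclopropane together, the Cope step expands the three-membered ring to the seven-membered ring, and the hydroazulene is then functionalised at C4, C5/C6 and C9/C10.
- Stereochemistry: C1 from the chiral dirhodium carboxylate in the cyclopropanation (the E olefin fixes the cis-divinyl arrangement); C8 (temporary) from the boat Cope; C4 by addition anti to the C1 methyl; C5 by equilibration to the trans-fused ketone; C6 by hydroxyl-delivered hydride; C10 by α-epoxidation anti to the C1 methyl, selenide opening with inversion at C9 and syn elimination through 8β-H.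

Key step: step 8

Remark (assumption): the enantiomer of Rh2(PTAD)4, dirhodium tetrakis[(1-adamantyl)(N-phthalimido)acetate] (a carboxylate of divalent rhodium), is taken to be the one that delivers the (1S,5R,6R) cyclopropane; the sense of induction has to be confirmed on the first run.

**Route**

Step 1
Reactants: 1 crotonaldehyde; 2 ethyl 2-(triphenyl-λ5-phosphanylidene)propanoate
Product: 3 ethyl (2E,4E)-2-methylhexa-2,4-dienoate
Conditions: CH2Cl2, 0 °C to rt
Reagents that add atoms: none
Why: Wittig olefination with a stabilised ylide, which should give the (2E)-trisubstituted enoate while the E geometry of crotonaldehyde is carried over.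

Step 2
Reactants: 3 ethyl (2E,4E)-2-methylhexa-2,4-dienoate
Product: 4 (2E,4E)-2-methylhexa-2,4-dien-1-ol
Conditions: i-Bu2AlH (2.2 equiv), CH2Cl2, −78 to 0 °C; aqueous potassium sodium tartrate
Reagents that add atoms: none
Why: 1,2-reduction of the conjugated ester by the aluminium hydride (DIBAL ester reduction) gives the allylic alcohol and leaves the diene alone.

Step 3
Reactants: 4 (2E,4E)-2-methylhexa-2,4-dien-1-ol
Product: 5 (2E,4E)-1-bromo-2-methylhexa-2,4-diene
Conditions: PBr3, pyridine (cat.), Et2O, −20 to 0 °C; used crude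
Reagents that add atoms: phosphorus tribromide, BrP(Br)Br
Why: Substitution of the primary allylic alcohol via its phosphite (SN2-type bromination) keeps both E olefins, the conjugated primary bromide being also the thermodynamic allylic isomer.

Step 4
Reactants: 5 (2E,4E)-1-bromo-2-methylhexa-2,4-diene; 6 acetylacetone
Product: 7 (7E,9E)-7-methylundeca-7,9-diene-2,4-dione
Conditions: 6, NaH, THF, 0 °C; n-BuLi, 0 °C; then 5, 0 °C to rt; aqueous NH4Cl
Reagents that add atoms: none
Why: γ-Alkylation of the β-diketone dianion: the terminal carbanion is the more reactive site and should displace the primary allylic bromide by SN2, joining C3 to C2 with the (E,E)-diene intact.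

Step 5
Reactants: 7 (7E,9E)-7-methylundeca-7,9-diene-2,4-dione
Product: 8 (7E,9E)-3-diazo-7-methylundeca-7,9-diene-2,4-dione
Conditions: 4-acetamidobenzenesulfonyl azide, Et3N, MeCN, 0 °C to rt
Reagents that add atoms: 4-acetamidobenzenesulfonyl azide, CC(=O)Nc1ccc(cc1)S(=O)(=O)N=[N+]=[N-]
Why: Regitz diazo transfer to the doubly activated methylene of the 1,3-diketone.

Step 6
Reactants: 8 (7E,9E)-3-diazo-7-methylundeca-7,9-diene-2,4-dione
Product: 9 (7E,9E)-2-(tert-butyldimethylsilyloxy)-3-diazo-7-methylundeca-1,7,9-trien-4-one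
Conditions: LiN(SiMe3)2 (1.05 equiv), THF, −78 °C; TBSOTf, −78 °C; cold aqueous NaHCO3, pentane; used at once
Reagents that add atoms: tert-butyldimethylsilyl trifluoromethanesulfonate, CC(C)(C)[Si](C)(C)OS(=O)(=O)C(F)(F)F
Why: Kinetic enolisation with the hindered amide base should take place at the methyl group rather than at the C3 methylene (the diazo carbon carries no hydrogen), and O-silylation of the lithium enolate gives the silyloxyvinyl diazoketone (kinetic silyl enol ether formation).

Step 7
Reactants: 9 (7E,9E)-2-(tert-butyldimethylsilyloxy)-3-diazo-7-methylundeca-1,7,9-trien-4-one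
Product: 10 (1S,5R,6R)-1-[1-(tert-butyldimethylsilyloxy)ethenyl]-5-methyl-6-[(E)-prop-1-enyl]bicyclo[3.1.0]hexan-2-one
Conditions: Rh2(PTAD)4 (1 mol %, one enantiomer, selected for (1S,5R,6R)-10), hexanes, slow addition of 9, −20 to 0 °C; cold filtration through Et3N-deactivated silica; kept cold
Reagents that add atoms: none
Why: Intramolecular cyclopropanation by the donor/acceptor rhodium carbenoid at the proximal E trisubstituted olefin closes the cyclopentanone and the three-membered ring at once; the concerted syn addition turns the E geometry into a 6-exo propenyl group cis to the silyloxyvinyl and methyl groups, and the chiral carboxylate ligands select the olefin face and so fix C1 together with C5 and C10.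

Step 8
Reactants: 10 (1S,5R,6R)-1-[1-(tert-butyldimethylsilyloxy)ethenyl]-5-methyl-6-[(E)-prop-1-enyl]bicyclo[3.1.0]hexan-2-one
Product: 11 (1R,8R)-6-(tert-butyldimethylsilyloxy)-1β,8α-dimethylhydroazulena-5,9-dien-4-one (C5=C6 silyl enol ether, C9=C10 olefin, C4 ketone)
Conditions: toluene (degassed, base-washed glassware), 80–100 °C
Reagents that add atoms: none
Why: Concerted [3,3] sigmatropic shift through a boat transition state in which the silyloxyvinyl and propenyl groups lie folded over the cyclopropane, the closest known reaction being the cis-divinylcyclopropane to cyclohepta-1,4-diene rearrangement that also follows carbenoid cyclopropanations of dienes. The seven-membered ring closes by union of the two vinyl termini (C7–C8) while the strained C5–C10 bond opens, a ring expansion in which the C1–C5 bond survives as the ring fusion and C1 is not touched. The one new stereocentre, C8, follows from the boat geometry and the E olefin: the methyl group points outward and ends trans to the C1 methyl (8α), the inward hydrogen ends 8β. The step needs the two vinyl groups cis, which the bridgehead and 6-exo positions fixed in step 7 guarantee, and it needs the Cope path to outrun the 1,5-homodienyl hydrogen shift from the syn C1 methyl, which the E geometry (only hydrogens point inward) and a temperature held at or below 100 °C should secure. C6 emerges as a single, regiodefined silyl enol ether conjugated to the C4 ketone.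

Step 9
Reactants: 11 (1R,8R)-6-(tert-butyldimethylsilyloxy)-1β,8α-dimethylhydroazulena-5,9-dien-4-one; 12 isopropylmagnesium chloride
Product: 14 trans-fused β-hydroxy ketone (4β-hydroxy-4α-isopropyl-1β,8α-dimethyl-5αH-hydroazul-9-en-6-one), via tertiary carbinol silyl enol ether 13 (not isolated)
Conditions: 12, CeCl3 (anhydrous), THF, −78 °C; AcOH, then Bu4NF, THF, −78 to 0 °C; DBU (0.2 equiv), CH2Cl2, rt
Reagents that add atoms: none
Why: Organocerium 1,2-addition (which suppresses enolisation and β-hydride reduction) to the C4 carbonyl of the vinylogous silyl ester should occur anti to the C1 methyl to give the 4β-carbinol, buffered fluoride then frees the C6 ketone without ionising the tertiary allylic alcohol, and base equilibration at C5 should favour the trans-fused ketone in which C6 is trans to the isopropyl group and hydrogen-bonded to the 4β-hydroxyl.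

Step 10
Reactants: 14 trans-fused β-hydroxy ketone
Product: 15 4α-isopropyl-1β,8α-dimethyl-5αH-hydroazul-9-ene-4β,6α-diol
Conditions: Me4NBH(OAc)3, MeCN–AcOH (1:1), −30 to −20 °C
Reagents that add atoms: none
Why: Evans–Saksena reduction: the triacetoxyborohydride, inert to the ketone by itself, exchanges a ligand for the C4 hydroxyl and delivers hydride internally to the β face of C6, giving the 6α-alcohol (anti 1,3-diol).

Step 11
Reactants: 15 4α-isopropyl-1β,8α-dimethyl-5αH-hydroazul-9-ene-4β,6α-diol
Product: 16 4β-hydroxy-4α-isopropyl-1β,8α-dimethyl-5αH-hydroazul-9-en-6α-yl 4-methoxybenzoate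
Conditions: 4-methoxybenzoyl chloride, pyridine, DMAP, CH2Cl2, 0 °C to rt
Reagents that add atoms: 4-methoxybenzoyl chloride, COc1ccc(cc1)C(Cl)=O
Why: DMAP-catalysed acylation reaches only the secondary C6 hydroxyl, the tertiary C4 hydroxyl next to the isopropyl group being too hindered.

Step 12
Reactants: 16 6α-(4-methoxybenzoate)
Product: 17 9α,10α-epoxy-4β-hydroxy-4α-isopropyl-1β,8α-dimethyl-5αH-hydroazulan-6α-yl 4-methoxybenzoate
Conditions: mCPBA, NaHCO3, CH2Cl2, 0 °C
Reagents that add atoms: 3-chloroperoxybenzoic acid, OOC(=O)c1cccc(Cl)c1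
Why: Prilezhaev epoxidation of the only olefin should take place on the α face, because in the trans-fused chair the pseudoaxial C1 methyl covers the β face of C10 while the 8α-methyl is pseudoequatorial.

Step 13
Reactants: 17 9α,10α-epoxide
Product: 20 4β,10α-dihydroxy-4α-isopropyl-1β,8-dimethyl-5αH-hydroazul-8-en-6α-yl 4-methoxybenzoate, via hydroxy selenide 18 (not isolated), via selenoxide 19 (not isolated)
Conditions: (PhSe)2, NaBH4, EtOH, rt to 60 °C; then THF, pyridine, 30% H2O2, 0 °C to rt
Reagents that add atoms: none
Why: Epoxide to allylic alcohol transposition by way of a β-hydroxy selenide: the selenolate opens the epoxide at C9 with inversion (C10 is neopentyl), and the selenoxide formed with H2O2 eliminates syn through the 8β-hydrogen, away from the carbinol carbon, giving the C8=C9 olefin with the 10α-hydroxyl inherited from the epoxide.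

Step 14
Reactants: 20 10α-allylic alcohol
Product: 21 10α-acetoxy-4β-hydroxy-4α-isopropyl-1β,8-dimethyl-5αH-hydroazul-8-en-6α-yl 4-methoxybenzoate (CNP0256979.2)
Conditions: Ac2O, pyridine, DMAP (cat.), CH2Cl2, rt
Reagents that add atoms: acetic anhydride, CC(=O)OC(C)=O
Why: DMAP-catalysed acetylation of the secondary allylic alcohol, the tertiary C4 hydroxyl staying free under these mild conditions.

**Compound list**

1 | crotonaldehyde, (E)-but-2-enal | C/C=C/C=O | starting material
2 | ethyl 2-(triphenyl-λ5-phosphanylidene)propanoate | CCOC(=O)C(C)=P(c1ccccc1)(c1ccccc1)c1ccccc1 | starting material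
3 | ethyl (2E,4E)-2-methylhexa-2,4-dienoate | CCOC(=O)/C(C)=C/C=C/C | intermediate
4 | (2E,4E)-2-methylhexa-2,4-dien-1-ol | OC/C(C)=C/C=C/C | intermediate
5 | (2E,4E)-1-bromo-2-methylhexa-2,4-diene | BrC/C(C)=C/C=C/C | intermediate
6 | acetylacetone, pentane-2,4-dione | CC(=O)CC(C)=O | starting material
7 | (7E,9E)-7-methylundeca-7,9-diene-2,4-dione | CC(=O)CC(=O)CC/C(C)=C/C=C/C | intermediate
8 | (7E,9E)-3-diazo-7-methylundeca-7,9-diene-2,4-dione | CC(=O)C(=[N+]=[N-])C(=O)CC/C(C)=C/C=C/C | intermediate
9 | (7E,9E)-2-(tert-butyldimethylsilyloxy)-3-diazo-7-methylundeca-1,7,9-trien-4-one | C=C(O[Si](C)(C)C(C)(C)C)C(=[N+]=[N-])C(=O)CC/C(C)=C/C=C/C | intermediate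
10 | (1S,5R,6R)-1-[1-(tert-butyldimethylsilyloxy)ethenyl]-5-methyl-6-[(E)-prop-1-enyl]bicyclo[3.1.0]hexan-2-one (6-exo propenyl, cis to methyl and silyloxyvinyl) | C=C(O[Si](C)(C)C(C)(C)C)[C@@]12C(=O)CC[C@]1(C)[C@H]2/C=C/C | intermediate
11 | (1R,8R)-6-(tert-butyldimethylsilyloxy)-1β,8α-dimethylhydroazulena-5,9-dien-4-one | CC(C)(C)[Si](C)(C)OC1=C2C(=O)CC[C@]2(C)C=C[C@H](C)C1 | intermediate
12 | isopropylmagnesium chloride | CC(C)[Mg]Cl | starting material
13 | 6-(tert-butyldimethylsilyloxy)-4α-isopropyl-1β,8α-dimethylhydroazulena-5,9-dien-4β-ol (formed in the flask) | CC(C)(C)[Si](C)(C)OC1=C2[C@](O)(C(C)C)CC[C@]2(C)C=C[C@H](C)C1 | intermediate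
14 | 4β-hydroxy-4α-isopropyl-1β,8α-dimethyl-5αH-hydroazul-9-en-6-one (trans-fused) | O=C1[C@H]2[C@](O)(C(C)C)CC[C@]2(C)C=C[C@H](C)C1 | intermediate
15 | 4α-isopropyl-1β,8α-dimethyl-5αH-hydroazul-9-ene-4β,6α-diol | O[C@@H]1[C@H]2[C@](O)(C(C)C)CC[C@]2(C)C=C[C@H](C)C1 | intermediate
16 | 4β-hydroxy-4α-isopropyl-1β,8α-dimethyl-5αH-hydroazul-9-en-6α-yl 4-methoxybenzoate | COc1ccc(cc1)C(=O)O[C@@H]2[C@H]3[C@](O)(C(C)C)CC[C@]3(C)C=C[C@H](C)C2 | intermediate
17 | 9α,10α-epoxy-4β-hydroxy-4α-isopropyl-1β,8α-dimethyl-5αH-hydroazulan-6α-yl 4-methoxybenzoate | COc1ccc(cc1)C(=O)O[C@@H]2[C@H]3[C@](O)(C(C)C)CC[C@]3(C)[C@@H]4O[C@@H]4[C@H](C)C2 | intermediate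
18 | 4β,10α-dihydroxy-4α-isopropyl-1β,8α-dimethyl-9β-(phenylselanyl)-5αH-hydroazulan-6α-yl 4-methoxybenzoate (formed in the flask) | COc1ccc(cc1)C(=O)O[C@@H]2[C@H]3[C@](O)(C(C)C)CC[C@]3(C)[C@H](O)[C@@H]([Se]c4ccccc4)[C@H](C)C2 | intermediate
19 | the Se-oxide of 18 (formed in the flask) | COc1ccc(cc1)C(=O)O[C@@H]2[C@H]3[C@](O)(C(C)C)CC[C@]3(C)[C@H](O)[C@@H]([Se](=O)c4ccccc4)[C@H](C)C2 | intermediate
20 | 4β,10α-dihydroxy-4α-isopropyl-1β,8-dimethyl-5αH-hydroazul-8-en-6α-yl 4-methoxybenzoate | COc1ccc(cc1)C(=O)O[C@@H]2[C@H]3[C@](O)(C(C)C)CC[C@]3(C)[C@H](O)C=C(C)C2 | intermediate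
21 | 10α-acetoxy-4β-hydroxy-4α-isopropyl-1β,8-dimethyl-5αH-hydroazul-8-en-6α-yl 4-methoxybenzoate (CNP0256979.2) | COc1ccc(C(=O)O[C@H]2CC(C)=C[C@@H](OC(C)=O)[C@@]3(C)CC[C@@](O)(C(C)C)[C@H]23)cc1 | target

**Step count and risks**

Total step count: 14. Longest linear sequence: 14 steps (from crotonaldehyde 1 to 21); the route is fully linear.

Steps most likely to fail:

1. Step 6. What may go wrong: loss of regiocontrol in the enolisation (deprotonation at the C3 methylene competing with the methyl group, or double silylation) and hydrolysis of the sensitive silyl dienol ether on handling. Fallback, setting out from 6 and 5 and coming back at 9: the enol ether is made on a symmetrical diazo diketone before the chain is attached. Diazo transfer to acetylacetone 6 (4-acetamidobenzenesulfonyl azide, Et3N, MeCN) gives 3-diazopentane-2,4-dione F1. TBSOTf and Et3N silylate one of its two equivalent acetyl groups to 4-(tert-butyldimethylsilyloxy)-3-diazopent-4-en-2-one F2. The remaining methyl ketone is then the only enolisable position, and its lithium enolate (LiN(SiMe3)2, THF–DMPU, −78 °C) is alkylated with bromide 5 to give 9.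

2. Step 7. What may go wrong: insufficient asymmetric induction by the chiral carboxylate catalyst. Fallback, setting out from 9 and coming back at 16: catalyst control is given up in favour of a resolution. Cyclisation of 9 with achiral Rh2(OAc)4 gives 10 together with its mirror image, the (1R,5S,6S)-cyclopropane F3. Steps 8 to 11, unchanged, carry the racemate on through the mirror-image Cope product F4, the mirror-image carbinol silyl enol ether F5 (not isolated), the mirror-image hydroxy ketone F6, the mirror-image diol F7 and the mirror-image anisoate F8. Preparative chromatography of the UV-active ester on a chiral stationary phase (amylose tris(3,5-dimethylphenylcarbamate)) removes F8 and returns enantiopure 16.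

3. Step 9. What may go wrong: the branched organometallic acting as a base or hydride donor toward the hindered vinylogous ester carbonyl instead of adding, and retro-aldol cleavage or incomplete epimerisation at C5 during the equilibration. Fallback, setting out from 11 and coming back at 14: an sp2 nucleophile is added and reduced afterwards. Isopropenylmagnesium bromide with CeCl3 (THF, −78 °C), which cannot deliver a β-hydride and is less basic, gives the isopropenyl carbinol silyl enol ether F9 (not isolated). The same buffered fluoride and DBU treatment gives 4β-hydroxy-4α-isopropenyl-1β,8α-dimethyl-5αH-hydroazul-9-en-6-one F10. Hydroxyl-directed hydrogenation with [Rh(nbd)(dppb)]BF4 and H2 in CH2Cl2, steered by the tertiary allylic hydroxyl, should saturate only the isopropenyl group and leave the hindered, undirected ring olefin, giving 14.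

Further compounds
F1 | step 6 | 3-diazopentane-2,4-dione | CC(=O)C(=[N+]=[N-])C(C)=O
F2 | step 6 | 4-(tert-butyldimethylsilyloxy)-3-diazopent-4-en-2-one | C=C(O[Si](C)(C)C(C)(C)C)C(=[N+]=[N-])C(C)=O
F3 | step 7 | (1R,5S,6S)-1-[1-(tert-butyldimethylsilyloxy)ethenyl]-5-methyl-6-[(E)-prop-1-enyl]bicyclo[3.1.0]hexan-2-one (mirror image of 10) | C=C(O[Si](C)(C)C(C)(C)C)[C@]12C(=O)CC[C@@]1(C)[C@@H]2/C=C/C
F4 | step 7 | (1S,8S)-6-(tert-butyldimethylsilyloxy)-1,8-dimethylhydroazulena-5,9-dien-4-one (mirror image of 11) | CC(C)(C)[Si](C)(C)OC1=C2C(=O)CC[C@@]2(C)C=C[C@@H](C)C1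
F5 | step 7 | mirror image of carbinol silyl enol ether 13 | CC(C)(C)[Si](C)(C)OC1=C2[C@@](O)(C(C)C)CC[C@@]2(C)C=C[C@@H](C)C1
F6 | step 7 | mirror image of hydroxy ketone 14 | O=C1[C@@H]2[C@@](O)(C(C)C)CC[C@@]2(C)C=C[C@@H](C)C1
F7 | step 7 | mirror image of diol 15 | O[C@H]1[C@@H]2[C@@](O)(C(C)C)CC[C@@]2(C)C=C[C@@H](C)C1
F8 | step 7 | mirror image of anisoate 16 | COc1ccc(cc1)C(=O)O[C@H]2[C@@H]3[C@@](O)(C(C)C)CC[C@@]3(C)C=C[C@@H](C)C2
F9 | step 9 | 6-(tert-butyldimethylsilyloxy)-4α-isopropenyl-1β,8α-dimethylhydroazulena-5,9-dien-4β-ol | CC(C)(C)[Si](C)(C)OC1=C2[C@](O)(C(C)=C)CC[C@]2(C)C=C[C@H](C)C1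
F10 | step 9 | 4β-hydroxy-4α-isopropenyl-1β,8α-dimethyl-5αH-hydroazul-9-en-6-one | O=C1[C@H]2[C@](O)(C(C)=C)CC[C@]2(C)C=C[C@H](C)C1
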